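**Retrosynthetic overview**
1. The target comes from opening a tricyclic dihydrocoumarin lactone. The lactone comes from a catalyst-controlled [3+3] union of a chroman-5-ol (free C6–H) and (E)-hex-2-enal, which sets the side-chain centre.
2. The C8-prenyl group comes from a para-Claisen–Cope shift of the 5-O-prenyl ether.
3. Key disconnection, C3–C4 (plus O1–C2) of the dihydropyran ring: a salicylaldehyde formyl carbon, masked as a 2-lithio-1,3-dithiane (acyl anion), and the neighbouring phenoxide displace both C–O bonds of the C2-symmetric cyclic sulfate of (2R,3R)-butane-2,3-diol. Double inversion sets C2 and C3 (trans) in one flask, and Raney Ni then turns C4 into CH2.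
4. The aryl dithiane comes from 2,6-dihydroxy-4-methoxybenzaldehyde, which comes from 2,4,6-trihydroxybenzaldehyde.
5. Ring order: the benzene ring is bought, the dihydropyran ring closes in the key step, and the lactone ring is made late and opened last.

Assumption: the facial sense quoted for the ligand in the step 8 fallback is taken by analogy. Both antipodes are sold, so the other one is used unchanged if the first run gives the (S) centre. Both antipodes of the triazolium salt in step 8 are also sold, and its hand is chosen to deliver the (R) centre, as checked in the first run.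

**Step 1**
Reactants: 1 2,4,6-trihydroxybenzaldehyde; 2 iodomethane
Product: 3 2,6-dihydroxy-4-methoxybenzaldehyde
Conditions: MeI (1.0 equiv), K2CO3 (1.0 equiv), acetone, 25 °C
Reagents that add atoms: iodomethane (2), CI
Why: Williamson O-methylation is selective because the 4-OH is the most acidic hydroxyl and the only one not hydrogen-bonded to the formyl oxygen, so one equivalent each of base and MeI caps it alone and leaves a symmetric resorcinol.

**Step 2**
Reactants: 3 2,6-dihydroxy-4-methoxybenzaldehyde; 4 propane-1,3-dithiol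
Product: 5 2-(1,3-dithian-2-yl)-5-methoxybenzene-1,3-diol
Conditions: HS(CH2)3SH (1.1 equiv), BF3·OEt2 (0.2 equiv), THF, 0 → 25 °C
Reagents that add atoms: propane-1,3-dithiol (4), SCCCS
Why: Lewis-acid-catalysed dithioacetalisation (Corey–Seebach masking) is fast for this electron-rich aldehyde and converts the electrophilic formyl carbon into a C–H acid (pKa about 31) that can be metalated later, while the phenols are untouched.

**Step 3**
Reactants: 6 (2R,3R)-butane-2,3-diol
Product: 8 (4R,5R)-4,5-dimethyl-1,3,2-dioxathiolane 2,2-dioxide, via cyclic sulfite 7 (not isolated)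
Conditions: SOCl2 (1.2 equiv), CH2Cl2, 40 °C; then RuCl3·xH2O (0.1 mol %), NaIO4 (1.5 equiv), MeCN–H2O, 0 °C
Reagents that add atoms: thionyl chloride, O=S(Cl)Cl; sodium periodate, [Na+].[O-]I(=O)(=O)=O
Why: The Gao–Sharpless cyclic sulfate synthesis (sulfite formation, then RuO4-catalysed S-oxidation) breaks no C–O bond, so both (R) centres pass unchanged into a C2-symmetric bis-electrophile whose two carbons are equivalent.

**Step 4 (key step)**
Reactants: 5 2-(1,3-dithian-2-yl)-5-methoxybenzene-1,3-diol; 8 (4R,5R)-4,5-dimethyl-1,3,2-dioxathiolane 2,2-dioxide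
Product: 11 (2S,3S)-7-methoxy-2,3-dimethylspiro[chromane-4,2'-[1,3]dithian]-5-ol, via sodium ether sulfate 9 (not isolated), via lithiated dithiane 10 (not isolated)
Conditions: NaH (1.05 equiv), THF–DMPU 5:1, 0 °C, then 8 (1.0 equiv), 25 °C, 3 h; cool to −78 °C, n-BuLi (2.2 equiv), −78 → 25 °C, 12 h; sat. aq NH4Cl
Reagents that add atoms: none
Why: Proposed new method: the phenoxide opens the cyclic sulfate by SN2 (inversion, C2 becomes S; no regiochemical issue because the two carbons are equivalent), the secondary alkyl sulfate stays as a latent leaving group, and metalation of the phenol and the dithiane C–H then turns the former formyl carbon into an acyl-anion equivalent that closes the ring by 6-exo-tet SN2 on the remaining carbinol-derived carbon (second inversion, sets C3, methyls trans), so two natively electrophilic carbons are joined; the closest known reaction types are Corey–Seebach dithiane alkylation and the two-stage double displacement of diol cyclic sulfates (malonates to cyclopropanes, primary phosphides to phospholanes with n-BuLi added in two portions).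

**Step 5**
Reactants: 11 (2S,3S)-7-methoxy-2,3-dimethylspiro[chromane-4,2'-[1,3]dithian]-5-ol
Product: 12 (2S,3R)-7-methoxy-2,3-dimethylchroman-5-ol
Conditions: Raney Ni (W-2, excess), EtOH, reflux
Reagents that add atoms: none
Why: Mozingo-type Raney Ni desulfurisation replaces both benzylic C–S bonds by C–H without touching the aryl ethers, the phenol or the two stereocentres (the C3 descriptor changes only through CIP ranking), and it is run before any alkene is present.

**Step 6**
Reactants: 12 (2S,3R)-7-methoxy-2,3-dimethylchroman-5-ol; 13 1-bromo-3-methylbut-2-ene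
Product: 14 (2S,3R)-7-methoxy-2,3-dimethyl-5-(3-methylbut-2-enyloxy)chromane
Conditions: prenyl bromide (1.2 equiv), K2CO3 (1.5 equiv), acetone, 50 °C
Reagents that add atoms: 1-bromo-3-methylbut-2-ene (13), CC(C)=CCBr
Why: Williamson etherification of the only phenol by the allylic bromide under weak-base conditions gives O- rather than C-alkylation and sets up the sigmatropic transfer.

**Step 7**
Reactants: 14 (2S,3R)-7-methoxy-2,3-dimethyl-5-(3-methylbut-2-enyloxy)chromane
Product: 17 (2S,3R)-7-methoxy-2,3-dimethyl-8-(3-methylbut-2-enyl)chroman-5-ol, via ortho-dienone 15 (not isolated), via para-dienone 16 (not isolated)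
Conditions: N,N-diethylaniline, 200 °C, sealed tube, 2 h
Reagents that add atoms: none
Why: In this aromatic para-Claisen rearrangement (Claisen then Cope) the first [3,3] shift places a 1,1-dimethylallyl group on C6 between two oxygens, strain in that dienone drives a second [3,3] shift to C8 faster than enolisation, and tautomerisation leaves the linear prenyl group para to the freed phenol, with no stereocentre involved.

**Step 8**
Reactants: 17 (2S,3R)-7-methoxy-2,3-dimethyl-8-(3-methylbut-2-enyl)chroman-5-ol; 18 (E)-hex-2-enal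
Product: 19 (4R,8S,9R)-5-methoxy-8,9-dimethyl-6-(3-methylbut-2-enyl)-4-propyl-3,4,9,10-tetrahydro-2H,8H-pyrano[2,3-f]chromen-2-one
Conditions: 18 (1.5 equiv), cis-2-mesityl-5a,10b-dihydro-4H,6H-indeno[2,1-b][1,2,4]triazolo[4,3-d][1,4]oxazin-2-ium tetrafluoroborate (10 mol %, as the single enantiomer that gives 19), DBU (20 mol %), DQ (3,3',5,5'-tetra-tert-butyl-4,4'-diphenoquinone, 1.2 equiv), 4 Å MS, toluene, 25 °C
Reagents that add atoms: (E)-hex-2-enal (18), CCC/C=C/C=O
Why: In this oxidative NHC-catalysed formal [3+3] annulation, DQ oxidises the Breslow intermediate of 18 to the α,β-unsaturated acyl azolium, the only free ring carbon (C6, ortho to the phenol) adds to its β-carbon and the phenol oxygen closes the lactone, while the aminoindanol backbone shields one face so the aryl carbon attacks the Re face and sets the (R) centre, and the minor diastereomer is removed by chromatography.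

**Step 9**
Reactants: 19 (4R,8S,9R)-5-methoxy-8,9-dimethyl-6-(3-methylbut-2-enyl)-4-propyl-3,4,9,10-tetrahydro-2H,8H-pyrano[2,3-f]chromen-2-one
Product: 20 (3R)-3-[(2S,3R)-5-hydroxy-7-methoxy-2,3-dimethyl-8-(3-methylbut-2-enyl)chroman-6-yl]hexanoic acid (target)
Conditions: LiOH (3 equiv), THF–H2O 3:1, 0 → 25 °C; cold 1 M HCl to pH 4, extract at once
Reagents that add atoms: lithium hydroxide, [Li+].[OH-]
Why: Saponification of the aryl ester lactone is fast under mild base, no stereocentre is α to a carbonyl so none can epimerise, and cold acidification to pH 4 with immediate extraction avoids relactonisation and protonation of the prenyl alkene.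

**Compound list**
1 | 2,4,6-trihydroxybenzaldehyde | O=Cc1c(O)cc(O)cc1O | starting material
2 | iodomethane | CI | starting material
3 | 2,6-dihydroxy-4-methoxybenzaldehyde | COc1cc(O)c(C=O)c(O)c1 | intermediate
4 | propane-1,3-dithiol | SCCCS | starting material
5 | 2-(1,3-dithian-2-yl)-5-methoxybenzene-1,3-diol | COc1cc(O)c(C2SCCCS2)c(O)c1 | intermediate
6 | (2R,3R)-butane-2,3-diol | C[C@@H](O)[C@@H](C)O | starting material
7 | (4R,5R)-4,5-dimethyl-1,3,2-dioxathiolane 2-oxide (cyclic sulfite, not isolated) | C[C@H]1OS(=O)O[C@@H]1C | intermediate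
8 | (4R,5R)-4,5-dimethyl-1,3,2-dioxathiolane 2,2-dioxide (cyclic sulfate) | C[C@H]1OS(=O)(=O)O[C@@H]1C | intermediate
9 | sodium (2R,3S)-3-[2-(1,3-dithian-2-yl)-3-hydroxy-5-methoxyphenoxy]butan-2-yl sulfate (not isolated) | COc1cc(O)c(C2SCCCS2)c(c1)O[C@@H](C)[C@@H](C)OS(=O)(=O)[O-].[Na+] | intermediate
10 | O,C-dilithio derivative of 9: lithium phenoxide and 2-lithio-1,3-dithiane (not isolated) | COc1cc(O[Li])c(C2([Li])SCCCS2)c(c1)O[C@@H](C)[C@@H](C)OS(=O)(=O)[O-].[Na+] | intermediate
11 | (2S,3S)-7-methoxy-2,3-dimethylspiro[chromane-4,2'-[1,3]dithian]-5-ol | COc1cc(O)c2c(c1)O[C@@H](C)[C@H](C)C23SCCCS3 | intermediate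
12 | (2S,3R)-7-methoxy-2,3-dimethylchroman-5-ol | COc1cc(O)c2c(c1)O[C@@H](C)[C@H](C)C2 | intermediate
13 | 1-bromo-3-methylbut-2-ene (prenyl bromide) | CC(C)=CCBr | starting material
14 | (2S,3R)-7-methoxy-2,3-dimethyl-5-(3-methylbut-2-enyloxy)chromane | COc1cc(OCC=C(C)C)c2c(c1)O[C@@H](C)[C@H](C)C2 | intermediate
15 | (2S,3R)-7-methoxy-2,3-dimethyl-6-(2-methylbut-3-en-2-yl)-3,4-dihydro-2H-chromen-5(6H)-one (ortho-dienone, C6 epimers, not isolated) | COC1=CC2=C(C[C@@H](C)[C@H](C)O2)C(=O)C1C(C)(C)C=C | intermediate
16 | (2S,3R)-7-methoxy-2,3-dimethyl-8-(3-methylbut-2-enyl)-3,4-dihydro-2H-chromen-5(8H)-one (para-dienone, C8 epimers, not isolated) | COC1=CC(=O)C2=C(O[C@@H](C)[C@H](C)C2)C1CC=C(C)C | intermediate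
17 | (2S,3R)-7-methoxy-2,3-dimethyl-8-(3-methylbut-2-enyl)chroman-5-ol | COc1cc(O)c2c(c1CC=C(C)C)O[C@@H](C)[C@H](C)C2 | intermediate
18 | (E)-hex-2-enal | CCC/C=C/C=O | starting material
19 | (4R,8S,9R)-5-methoxy-8,9-dimethyl-6-(3-methylbut-2-enyl)-4-propyl-3,4,9,10-tetrahydro-2H,8H-pyrano[2,3-f]chromen-2-one | CCC[C@@H]1CC(=O)Oc2c1c(OC)c(CC=C(C)C)c1c2C[C@@H](C)[C@H](C)O1 | intermediate
20 | (3R)-3-[(2S,3R)-5-hydroxy-7-methoxy-2,3-dimethyl-8-(3-methylbut-2-enyl)chroman-6-yl]hexanoic acid | CCC[C@H](CC(=O)O)c1c(O)c2c(c(CC=C(C)C)c1OC)O[C@@H](C)[C@H](C)C2 | target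

**Totals**
Total step count: 9. Longest linear sequence: 8 (steps 1, 2, 4, 5, 6, 7, 8, 9). Step 3 is a one-step side branch.

**Steps most likely to fail and their fallbacks**

Step 4 is the riskiest. A hindered tertiary carbanion must displace a secondary sulfate, and elimination to an enol or allyl ether may win. The fallback sets out from 3 and comes back at 12. It keeps the masked-acyl-anion logic but changes the acceptor from an sp3 C–O carbon to an alkene. Aldehyde 3 is etherified once under Mitsunobu conditions (PPh3, DIAD, THF, 0 °C) with commercial (R)-but-3-en-2-ol. Inversion gives (S)-2-(but-3-en-2-yloxy)-6-hydroxy-4-methoxybenzaldehyde F1. A thiazolylidene carbene then converts the formyl group into its Breslow intermediate (3-mesityl-5,6,7,8-tetrahydro-4H-cyclohepta[d]thiazol-3-ium perchlorate 20 mol %, DBU, 1,4-dioxane, 80–100 °C, short contact time to limit retro-oxa-Michael erosion at C2). This intermediate adds across the unactivated vinyl group (intramolecular hydroacylation). After base equilibration at C3 the product is the trans ketone (2S,3S)-5-hydroxy-7-methoxy-2,3-dimethylchroman-4-one F2. Ionic hydrogenation (Et3SiH, CF3CO2H, 0 → 25 °C) removes the benzylic carbonyl and delivers 12.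

Step 7 may stop at the ortho stage if dienone 15 enolises, giving the 6-(1,1-dimethylallyl) phenol. The fallback sets out from 12 and comes back at 17. It replaces the sigmatropic transfer with halogenation and cross-coupling. Para-selective bromination (NBS, MeCN, −20 °C) gives (2S,3R)-8-bromo-7-methoxy-2,3-dimethylchroman-5-ol F3. A Stille coupling with tributyl(3-methylbut-2-enyl)stannane (Pd(PPh3)4 5 mol %, DMF, 90 °C) then installs the linear prenyl group and gives 17.

Step 8 may end in simple O-acylation, or may show poor facial control with a β-alkyl enal. The fallback sets out from 17 and comes back at 19. It moves the stereo-defining event from C–C bond formation to hydride delivery. Pd-catalysed hydroarylation and lactonisation of 17 with ethyl hex-2-ynoate (Pd2(dba)3·CHCl3 2.5 mol %, NaOAc, HCO2H, 35 °C) gives the flat coumarin (8S,9R)-5-methoxy-8,9-dimethyl-6-(3-methylbut-2-enyl)-4-propyl-9,10-dihydro-2H,8H-pyrano[2,3-f]chromen-2-one F4. Copper hydride conjugate reduction then sets the (4R) centre and gives 19 (Cu(OAc)2·H2O 5 mol %, (S)-DTBM-SEGPHOS, (EtO)2MeSiH, t-BuOH, toluene, 0 °C).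

**Further compounds**
F1 | step 4 | (S)-2-(but-3-en-2-yloxy)-6-hydroxy-4-methoxybenzaldehyde | COc1cc(O)c(C=O)c(c1)O[C@@H](C)C=C
F2 | step 4 | (2S,3S)-5-hydroxy-7-methoxy-2,3-dimethylchroman-4-one | COc1cc(O)c2c(c1)O[C@@H](C)[C@H](C)C2=O
F3 | step 7 | (2S,3R)-8-bromo-7-methoxy-2,3-dimethylchroman-5-ol | COc1cc(O)c2c(c1Br)O[C@@H](C)[C@H](C)C2
F4 | step 8 | (8S,9R)-5-methoxy-8,9-dimethyl-6-(3-methylbut-2-enyl)-4-propyl-9,10-dihydro-2H,8H-pyrano[2,3-f]chromen-2-one | CCCC1=CC(=O)Oc2c1c(OC)c(CC=C(C)C)c1c2C[C@@H](C)[C@H](C)O1
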